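**Retrosynthetic overview**
- With the rings lettered A to G from the 2,4,6-trihydroxyphenoxy end, ring E has four contiguous oxygen-bearing carbons C2–C5 that map onto the four carbons of dimethyl squarate, while C1 (bonded to the ring D oxygen) and C6–H map onto a 1-aryloxyvinyl group. C1–C2 is made by adding the vinyl anion to squarate and C5–C6 by electrocyclic ring expansion. Ring C has the same substitution pattern, so the one ring-expansion product serves as both the D–E unit and the B–C unit.
- To tell the two hydroquinone oxygens apart, the carbinol oxygen carries a MOM group through the rearrangement; the ketene-derived C5 hydroxyl is then methylated and the hindered C2 hydroxyl released.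
- The other four ether bonds (F–G, E–F, C–D, A–B) each join a phenol oxygen flanked by two oxygenated carbons to an aryl carbon flanked by two hydrogens. F–G is made by Chan–Lam coupling and the rest by Pd-catalysed C–O coupling, with the silyl ethers of rings D and B turned into triflates.
- Order: rings A, B, D, F and G come from benzenoid starting materials; rings E and C are formed in step 6; assembly runs from G to A and ends with cleavage of all eighteen methyl ethers.

Key step: step 6

Remark: the target has no stereocentre; the only one on the route (the carbinol carbon of the cyclobutenones) is racemic and vanishes on aromatisation. 4-Bromo-2,6-dimethoxyphenol, 3,4,5-trimethoxyphenylboronic acid and 2,4,6-trimethoxyphenol are taken as commercial.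

**Route**

Step 1
Reactants: 1 2,6-dimethoxy-1,4-benzoquinone
Product: 2 2,6-dimethoxybenzene-1,4-diol
Conditions: H2 (1 atm), 10% Pd/C, EtOAc, rt; filtered under argon and used at once
Reagents that add atoms: none
Why: Catalytic hydrogenation reduces the quinone to the hydroquinone (quinone reduction) and leaves no reagent residue.

Step 2
Reactants: 2 2,6-dimethoxybenzene-1,4-diol
Product: 3 2,6-dimethoxy-4-(triisopropylsilyloxy)phenol
Conditions: TIPSCl (1.0 equiv), imidazole, DMF, 0 °C
Reagents that add atoms: triisopropylsilyl chloride, CC(C)[Si](Cl)(C(C)C)C(C)C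
Why: Chemoselective O-silylation, since the bulky chlorosilane should react at the C4 hydroxyl with two ortho hydrogens and not at the C1 hydroxyl shielded by two methoxy groups.

Step 3
Reactants: 3 2,6-dimethoxy-4-(triisopropylsilyloxy)phenol; 4 vinyl acetate
Product: 5 triisopropyl[3,5-dimethoxy-4-(vinyloxy)phenoxy]silane
Conditions: [Ir(cod)Cl]2 (1 mol%), Na2CO3, toluene, 100 °C
Reagents that add atoms: none
Why: Iridium-catalysed transfer vinylation of a phenol with vinyl acetate (addition of the aryloxide to the coordinated vinyl ester, then loss of acetate) should tolerate the silyl ether.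

Step 4
Reactants: 5 triisopropyl[3,5-dimethoxy-4-(vinyloxy)phenoxy]silane; 6 dimethyl squarate (3,4-dimethoxycyclobut-3-ene-1,2-dione)
Product: 9 racemic 4-hydroxy-2,3-dimethoxy-4-{1-[2,6-dimethoxy-4-(triisopropylsilyloxy)phenoxy]vinyl}cyclobut-2-en-1-one, via 1-aryloxyvinyllithium 7 (not isolated), via lithium alkoxide 8 (not isolated)
Conditions: t-BuLi (1.1 equiv), THF, −78 °C; then 6 in THF, −78 °C; aq NH4Cl at −78 °C
Reagents that add atoms: none
Why: α-Lithiation of the enol ether at the oxygen-bearing sp2 carbon followed by 1,2-addition to one of the two equivalent squarate carbonyls should give the carbinol, whose new stereocentre forms as a racemate and is erased in step 6.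

Step 5
Reactants: 9 racemic 4-hydroxy-2,3-dimethoxy-4-{1-[2,6-dimethoxy-4-(triisopropylsilyloxy)phenoxy]vinyl}cyclobut-2-en-1-one
Product: 10 racemic 2,3-dimethoxy-4-(methoxymethoxy)-4-{1-[2,6-dimethoxy-4-(triisopropylsilyloxy)phenoxy]vinyl}cyclobut-2-en-1-one
Conditions: MOMCl, iPr2NEt, Bu4NI (cat.), CH2Cl2, 0 °C to rt
Reagents that add atoms: chloromethyl methyl ether, COCCl
Why: O-Alkylation of the tertiary alcohol (MOM protection) under amine base marks the carbinol oxygen, which becomes the C2 oxygen of ring E, so that the two hydroquinone oxygens stay distinguishable.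

Step 6
Reactants: 10 racemic 2,3-dimethoxy-4-(methoxymethoxy)-4-{1-[2,6-dimethoxy-4-(triisopropylsilyloxy)phenoxy]vinyl}cyclobut-2-en-1-one
Product: 13 5-[2,6-dimethoxy-4-(triisopropylsilyloxy)phenoxy]-2,3-dimethoxy-4-(methoxymethoxy)phenol, via dienylketene 11 (not isolated), via cyclohexadienone 12 (not isolated)
Conditions: toluene (degassed), 110 °C, argon
Reagents that add atoms: none
Why: Thermal conrotatory 4π electrocyclic opening of the C1–C4 bond of the cyclobutenone should give dienylketene 11, and the one selectivity needed, the torquoselectivity, is secured by the donor methoxymethoxy oxygen on C4, which rotates outward and so turns the 1-aryloxyvinyl group inward, cis to the ketene. A thermal disrotatory 6π electrocyclisation then bonds the ketene carbon to the vinyl CH2 terminus (the C5–C6 bond in the ring E numbering of the target) and closes ring E as cyclohexa-2,4-dienone 12, which enolises to the phenol. The closest known reaction type is the Moore rearrangement of 4-alkenyl-4-alkoxycyclobutenones to monoprotected hydroquinones. No stereocentre is formed, and the racemic carbinol centre of 10 disappears on aromatisation. The oxygen pattern follows from connectivity alone: the carbinol oxygen with its MOM group becomes the C2 oxygen between the ring D ether and a methoxy group, the ketene oxygen becomes the free C5 hydroxyl, and the two squarate methoxy groups sit on C3 and C4.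

Step 7
Reactants: 13 5-[2,6-dimethoxy-4-(triisopropylsilyloxy)phenoxy]-2,3-dimethoxy-4-(methoxymethoxy)phenol
Product: 14 triisopropyl{3,5-dimethoxy-4-[3,4,5-trimethoxy-2-(methoxymethoxy)phenoxy]phenoxy}silane
Conditions: MeI, K2CO3, acetone, 40 °C
Reagents that add atoms: iodomethane, CI
Why: Williamson O-methylation of the only free phenol (ring E C5) under mild carbonate conditions should leave the aryl silyl ether and the MOM acetal intact.

Step 8
Reactants: 14 triisopropyl{3,5-dimethoxy-4-[3,4,5-trimethoxy-2-(methoxymethoxy)phenoxy]phenoxy}silane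
Product: 15 6-[2,6-dimethoxy-4-(triisopropylsilyloxy)phenoxy]-2,3,4-trimethoxyphenol
Conditions: HCl (cat.), MeOH, 40 °C
Reagents that add atoms: none
Why: Acid-catalysed transacetalisation to methanol removes the aryl MOM ether, while the aryl triisopropylsilyl ether and the methyl ethers are stable to dilute methanolic HCl.

Step 9
Reactants: 16 4-bromo-2,6-dimethoxyphenol; 17 3,4,5-trimethoxyphenylboronic acid
Product: 18 5-bromo-1,3-dimethoxy-2-(3,4,5-trimethoxyphenoxy)benzene
Conditions: Cu(OAc)2 (1 equiv), pyridine, 4 Å molecular sieves, CH2Cl2, air, rt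
Reagents that add atoms: none
Why: Chan–Lam oxidative O-arylation (copper-mediated, air as terminal oxidant) proceeds at room temperature with doubly ortho-substituted phenols and should leave the aryl bromide untouched.

Step 10
Reactants: 15 6-[2,6-dimethoxy-4-(triisopropylsilyloxy)phenoxy]-2,3,4-trimethoxyphenol; 18 5-bromo-1,3-dimethoxy-2-(3,4,5-trimethoxyphenoxy)benzene
Product: 19 triisopropyl(3,5-dimethoxy-4-{3,4,5-trimethoxy-2-[3,5-dimethoxy-4-(3,4,5-trimethoxyphenoxy)phenoxy]phenoxy}phenoxy)silane (rings D–E–F–G)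
Conditions: Pd(OAc)2 (5 mol%), tBuXPhos (2-di-tert-butylphosphino-2',4',6'-triisopropylbiphenyl), K3PO4, toluene, 100 °C
Reagents that add atoms: none
Why: Pd-catalysed C–O cross-coupling (Buchwald–Hartwig diaryl ether synthesis) with a bulky di-tert-butylbiarylphosphine suits an ortho-disubstituted phenoxide and an aryl bromide flanked only by hydrogens, and K3PO4 in toluene should spare the silyl ether.

Step 11
Reactants: 19 triisopropyl(3,5-dimethoxy-4-{3,4,5-trimethoxy-2-[3,5-dimethoxy-4-(3,4,5-trimethoxyphenoxy)phenoxy]phenoxy}phenoxy)silane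
Product: 20 3,5-dimethoxy-4-{3,4,5-trimethoxy-2-[3,5-dimethoxy-4-(3,4,5-trimethoxyphenoxy)phenoxy]phenoxy}phenol
Conditions: Bu4NF, AcOH, THF, 0 °C
Reagents that add atoms: none
Why: Fluoride-mediated cleavage of the aryl silyl ether, buffered with acetic acid so that the electron-rich phenoxide is not exposed to air oxidation.

Step 12
Reactants: 20 3,5-dimethoxy-4-{3,4,5-trimethoxy-2-[3,5-dimethoxy-4-(3,4,5-trimethoxyphenoxy)phenoxy]phenoxy}phenol
Product: 21 3,5-dimethoxy-4-{3,4,5-trimethoxy-2-[3,5-dimethoxy-4-(3,4,5-trimethoxyphenoxy)phenoxy]phenoxy}phenyl trifluoromethanesulfonate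
Conditions: Tf2O, pyridine, CH2Cl2, 0 °C
Reagents that add atoms: trifluoromethanesulfonic anhydride, O=S(=O)(OS(=O)(=O)C(F)(F)F)C(F)(F)F
Why: O-Sulfonylation of the single unhindered phenol turns the ring D oxygen into a leaving group for cross-coupling.

Step 13
Reactants: 21 3,5-dimethoxy-4-{3,4,5-trimethoxy-2-[3,5-dimethoxy-4-(3,4,5-trimethoxyphenoxy)phenoxy]phenoxy}phenyl trifluoromethanesulfonate; 15 6-[2,6-dimethoxy-4-(triisopropylsilyloxy)phenoxy]-2,3,4-trimethoxyphenol (1.5 equiv)
Product: 22 hexamer silyl ether (rings B to G): 15 in which the phenolic hydrogen is replaced by the 3,5-dimethoxy-4-{3,4,5-trimethoxy-2-[3,5-dimethoxy-4-(3,4,5-trimethoxyphenoxy)phenoxy]phenoxy}phenyl group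
Conditions: Pd(OAc)2 (10 mol%), tBuXPhos, K3PO4, toluene, 100 °C
Reagents that add atoms: none
Why: Pd-catalysed C–O cross-coupling of an aryl triflate with a phenol (Buchwald–Hartwig etherification), in which the crowded phenoxide favours C–O reductive elimination and the triflate carbon has only ortho hydrogens.

Step 14
Reactants: 22 hexamer silyl ether (rings B to G)
Product: 23 hexamer phenol (rings B to G): 22 with the triisopropylsilyl group replaced by hydrogen
Conditions: Bu4NF, AcOH, THF, 0 °C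
Reagents that add atoms: none
Why: Buffered fluoride-mediated desilylation, as in step 11.

Step 15
Reactants: 23 hexamer phenol (rings B to G)
Product: 24 hexamer triflate (rings B to G): trifluoromethanesulfonate ester of 23
Conditions: Tf2O, pyridine, CH2Cl2, 0 °C
Reagents that add atoms: trifluoromethanesulfonic anhydride, O=S(=O)(OS(=O)(=O)C(F)(F)F)C(F)(F)F
Why: O-Sulfonylation of the only free phenol (ring B C1), as in step 12.

Step 16
Reactants: 24 hexamer triflate (rings B to G); 25 2,4,6-trimethoxyphenol (2 equiv)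
Product: 26 octadeca-O-methyl ether of the target (rings A to G): 24 with the triflate replaced by a 2,4,6-trimethoxyphenoxy group
Conditions: Pd(OAc)2 (10 mol%), tBuXPhos, K3PO4, toluene, 100 °C
Reagents that add atoms: none
Why: The same Pd-catalysed C–O cross-coupling of an aryl triflate, here with a small doubly ortho-substituted phenol used in excess.

Step 17
Reactants: 26 octadeca-O-methyl ether of the target
Product: 27 target CNP0292517.0 (free octadecahydroxy heptamer)
Conditions: BBr3 (excess), CH2Cl2, −78 °C to rt, argon; MeOH then H2O; Sephadex LH-20 under argon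
Reagents that add atoms: none
Why: BBr3-mediated cleavage of aryl methyl ethers (Lewis acid complexation, then bromide attack at methyl) should free all eighteen hydroxyls while the diaryl ether bonds are inert.

**Compound list**

1 | 2,6-dimethoxy-1,4-benzoquinone | COC1=CC(=O)C=C(OC)C1=O | starting material
2 | 2,6-dimethoxybenzene-1,4-diol | COc1cc(O)cc(OC)c1O | intermediate
3 | 2,6-dimethoxy-4-(triisopropylsilyloxy)phenol | COc1cc(O[Si](C(C)C)(C(C)C)C(C)C)cc(OC)c1O | intermediate
4 | vinyl acetate | C=COC(C)=O | starting material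
5 | triisopropyl[3,5-dimethoxy-4-(vinyloxy)phenoxy]silane | C=COc1c(OC)cc(O[Si](C(C)C)(C(C)C)C(C)C)cc1OC | intermediate
6 | dimethyl squarate (3,4-dimethoxycyclobut-3-ene-1,2-dione) | COC1=C(OC)C(=O)C1=O | starting material
7 | 1-[2,6-dimethoxy-4-(triisopropylsilyloxy)phenoxy]vinyllithium | [Li]C(=C)Oc1c(OC)cc(O[Si](C(C)C)(C(C)C)C(C)C)cc1OC | intermediate (not isolated)
8 | lithium alkoxide of 9 (racemic) | COC1=C(OC)C(O[Li])(C(=C)Oc2c(OC)cc(O[Si](C(C)C)(C(C)C)C(C)C)cc2OC)C1=O | intermediate (not isolated)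
9 | racemic 4-hydroxy-2,3-dimethoxy-4-{1-[2,6-dimethoxy-4-(triisopropylsilyloxy)phenoxy]vinyl}cyclobut-2-en-1-one | COC1=C(OC)C(O)(C(=C)Oc2c(OC)cc(O[Si](C(C)C)(C(C)C)C(C)C)cc2OC)C1=O | intermediate
10 | racemic 2,3-dimethoxy-4-(methoxymethoxy)-4-{1-[2,6-dimethoxy-4-(triisopropylsilyloxy)phenoxy]vinyl}cyclobut-2-en-1-one | COC1=C(OC)C(OCOC)(C(=C)Oc2c(OC)cc(O[Si](C(C)C)(C(C)C)C(C)C)cc2OC)C1=O | intermediate
11 | (3Z)-5-[2,6-dimethoxy-4-(triisopropylsilyloxy)phenoxy]-2,3-dimethoxy-4-(methoxymethoxy)hexa-1,3,5-trien-1-one (dienylketene) | O=C=C(OC)/C(OC)=C(OCOC)\C(=C)Oc1c(OC)cc(O[Si](C(C)C)(C(C)C)C(C)C)cc1OC | intermediate (not isolated)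
12 | 5-[2,6-dimethoxy-4-(triisopropylsilyloxy)phenoxy]-2,3-dimethoxy-4-(methoxymethoxy)cyclohexa-2,4-dien-1-one | O=C1CC(Oc2c(OC)cc(O[Si](C(C)C)(C(C)C)C(C)C)cc2OC)=C(OCOC)C(OC)=C1OC | intermediate (not isolated)
13 | 5-[2,6-dimethoxy-4-(triisopropylsilyloxy)phenoxy]-2,3-dimethoxy-4-(methoxymethoxy)phenol | COc1c(O)cc(Oc2c(OC)cc(O[Si](C(C)C)(C(C)C)C(C)C)cc2OC)c(OCOC)c1OC | intermediate
14 | triisopropyl{3,5-dimethoxy-4-[3,4,5-trimethoxy-2-(methoxymethoxy)phenoxy]phenoxy}silane | COc1c(OC)cc(Oc2c(OC)cc(O[Si](C(C)C)(C(C)C)C(C)C)cc2OC)c(OCOC)c1OC | intermediate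
15 | 6-[2,6-dimethoxy-4-(triisopropylsilyloxy)phenoxy]-2,3,4-trimethoxyphenol (D–E and B–C building block) | COc1c(OC)cc(Oc2c(OC)cc(O[Si](C(C)C)(C(C)C)C(C)C)cc2OC)c(O)c1OC | intermediate
16 | 4-bromo-2,6-dimethoxyphenol | COc1cc(Br)cc(OC)c1O | starting material
17 | 3,4,5-trimethoxyphenylboronic acid | COc1cc(B(O)O)cc(OC)c1OC | starting material
18 | 5-bromo-1,3-dimethoxy-2-(3,4,5-trimethoxyphenoxy)benzene (rings F–G) | COc1cc(Br)cc(OC)c1Oc1cc(OC)c(OC)c(OC)c1 | intermediate
19 | triisopropyl(3,5-dimethoxy-4-{3,4,5-trimethoxy-2-[3,5-dimethoxy-4-(3,4,5-trimethoxyphenoxy)phenoxy]phenoxy}phenoxy)silane (rings D–G) | COc1c(OC)cc(Oc2c(OC)cc(O[Si](C(C)C)(C(C)C)C(C)C)cc2OC)c(Oc2cc(OC)c(Oc3cc(OC)c(OC)c(OC)c3)c(OC)c2)c1OC | intermediate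
20 | 3,5-dimethoxy-4-{3,4,5-trimethoxy-2-[3,5-dimethoxy-4-(3,4,5-trimethoxyphenoxy)phenoxy]phenoxy}phenol | COc1c(OC)cc(Oc2c(OC)cc(O)cc2OC)c(Oc2cc(OC)c(Oc3cc(OC)c(OC)c(OC)c3)c(OC)c2)c1OC | intermediate
21 | 3,5-dimethoxy-4-{3,4,5-trimethoxy-2-[3,5-dimethoxy-4-(3,4,5-trimethoxyphenoxy)phenoxy]phenoxy}phenyl trifluoromethanesulfonate | COc1c(OC)cc(Oc2c(OC)cc(OS(=O)(=O)C(F)(F)F)cc2OC)c(Oc2cc(OC)c(Oc3cc(OC)c(OC)c(OC)c3)c(OC)c2)c1OC | intermediate
22 | hexamer silyl ether (rings B to G) | COc1c(OC)cc(Oc2c(OC)cc(O[Si](C(C)C)(C(C)C)C(C)C)cc2OC)c(Oc3cc(OC)c(Oc4cc(OC)c(OC)c(OC)c4Oc4cc(OC)c(Oc5cc(OC)c(OC)c(OC)c5)c(OC)c4)c(OC)c3)c1OC | intermediate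
23 | hexamer phenol (rings B to G) | COc1c(OC)cc(Oc2c(OC)cc(O)cc2OC)c(Oc3cc(OC)c(Oc4cc(OC)c(OC)c(OC)c4Oc4cc(OC)c(Oc5cc(OC)c(OC)c(OC)c5)c(OC)c4)c(OC)c3)c1OC | intermediate
24 | hexamer triflate (rings B to G) | COc1c(OC)cc(Oc2c(OC)cc(OS(=O)(=O)C(F)(F)F)cc2OC)c(Oc3cc(OC)c(Oc4cc(OC)c(OC)c(OC)c4Oc4cc(OC)c(Oc5cc(OC)c(OC)c(OC)c5)c(OC)c4)c(OC)c3)c1OC | intermediate
25 | 2,4,6-trimethoxyphenol | COc1cc(OC)c(O)c(OC)c1 | starting material
26 | octadeca-O-methyl ether of the target (rings A to G) | COc1c(OC)cc(Oc2c(OC)cc(Oc6c(OC)cc(OC)cc6OC)cc2OC)c(Oc3cc(OC)c(Oc4cc(OC)c(OC)c(OC)c4Oc4cc(OC)c(Oc5cc(OC)c(OC)c(OC)c5)c(OC)c4)c(OC)c3)c1OC | intermediate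
27 | target CNP0292517.0 (achiral) | Oc1cc(O)c(Oc2cc(O)c(Oc3cc(O)c(O)c(O)c3Oc3cc(O)c(Oc4cc(O)c(O)c(O)c4Oc4cc(O)c(Oc5cc(O)c(O)c(O)c5)c(O)c4)c(O)c3)c(O)c2)c(O)c1 | target

**Step count and risks**

Total step count: 17. Longest linear sequence: 16 steps (steps 1 to 8, then 10 to 17); step 9 is the only branch.

Steps most likely to fail:

Step 4. The base may remove a ring D hydrogen lying between the methoxy and silyloxy groups instead of the vinyl α-hydrogen, or the vinyllithium may expel lithium aryloxide before it meets the squarate. The fallback sets out from 3 and takes ring E from an existing benzene ring. Rieche formylation (Cl2CHOMe, TiCl4, CH2Cl2) of commercial 5-fluoro-1,2,3-trimethoxybenzene should give 6-fluoro-2,3,4-trimethoxybenzaldehyde F1. Nucleophilic aromatic substitution of its fluoride, activated by the ortho formyl group, with the potassium salt of 3 (KN(SiMe3)2, DMSO, 90 °C) should give 6-[2,6-dimethoxy-4-(triisopropylsilyloxy)phenoxy]-2,3,4-trimethoxybenzaldehyde F2. Baeyer–Villiger (Dakin-type) oxidation with mCPBA in CH2Cl2 should give 6-[2,6-dimethoxy-4-(triisopropylsilyloxy)phenoxy]-2,3,4-trimethoxyphenyl formate F3, and methanolysis (Et3N, MeOH) comes back to the route at 15.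

Step 13. Triflyl transfer from the aryl triflate to the hindered phenoxide (S–O cleavage) and slow C–O reductive elimination from a crowded arylpalladium phenoxide may stop the coupling of the two large fragments. The fallback sets out from 21 and replaces the Pd-catalysed etherification by a copper-mediated oxidative coupling at room temperature. Miyaura-type borylation (Pd(OAc)2, XPhos, KOAc, B2(OH)4, EtOH, 80 °C) should give (3,5-dimethoxy-4-{3,4,5-trimethoxy-2-[3,5-dimethoxy-4-(3,4,5-trimethoxyphenoxy)phenoxy]phenoxy}phenyl)boronic acid F4, and Chan–Lam coupling of it with 15 (Cu(OAc)2, pyridine, 4 Å molecular sieves, CH2Cl2, air, rt) comes back at 22.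

Step 17. Cleavage of eighteen methyl ethers may stop short, leaving partly methylated material, and the free polyphenol may oxidise in air during isolation. The fallback sets out from 26: after BBr3 treatment the crude product is acetylated at once (Ac2O, pyridine) to the octadecaacetate of the target F5, which is stable and can be purified on silica, with under-demethylated fractions recycled. Acid methanolysis (HCl in MeOH generated from AcCl, argon) then comes back at 27.

**Further compounds**

F1 | step 4 | 6-fluoro-2,3,4-trimethoxybenzaldehyde | COc1cc(F)c(C=O)c(OC)c1OC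
F2 | step 4 | 6-[2,6-dimethoxy-4-(triisopropylsilyloxy)phenoxy]-2,3,4-trimethoxybenzaldehyde | COc1cc(Oc2c(OC)cc(O[Si](C(C)C)(C(C)C)C(C)C)cc2OC)c(C=O)c(OC)c1OC
F3 | step 4 | 6-[2,6-dimethoxy-4-(triisopropylsilyloxy)phenoxy]-2,3,4-trimethoxyphenyl formate | COc1cc(Oc2c(OC)cc(O[Si](C(C)C)(C(C)C)C(C)C)cc2OC)c(OC=O)c(OC)c1OC
F4 | step 13 | (3,5-dimethoxy-4-{3,4,5-trimethoxy-2-[3,5-dimethoxy-4-(3,4,5-trimethoxyphenoxy)phenoxy]phenoxy}phenyl)boronic acid | COc1c(OC)cc(Oc2c(OC)cc(B(O)O)cc2OC)c(Oc2cc(OC)c(Oc3cc(OC)c(OC)c(OC)c3)c(OC)c2)c1OC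
F5 | step 17 | octadecaacetate of the target | CC(=O)Oc1cc(OC(C)=O)c(Oc2cc(OC(C)=O)c(Oc3cc(OC(C)=O)c(OC(C)=O)c(OC(C)=O)c3Oc3cc(OC(C)=O)c(Oc4cc(OC(C)=O)c(OC(C)=O)c(OC(C)=O)c4Oc4cc(OC(C)=O)c(Oc5cc(OC(C)=O)c(OC(C)=O)c(OC(C)=O)c5)c(OC(C)=O)c4)c(OC(C)=O)c3)c(OC(C)=O)c2)c(OC(C)=O)c1
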